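## Structural features

The target is one cyclohexane ring. C1 is quaternary and carries a free carboxyl group and an acyloxy group; C3, C4 and C5 form a contiguous row of three oxygenated stereocentres, separated from C1 by the C2 and C6 methylenes. O1, O3 and O4 lie on one face and O5 and the carboxyl group on the other, so O3/O4 is a cis pair and O4/O5 a trans-diequatorial pair, exactly as in (−)-quinic acid. Two (E)-3-(3,4-dihydroxyphenyl)prop-2-enoyl (caffeoyl) chains are bound as esters, one to the tertiary O1 and one to the axial secondary O3, which stand 1,3-diaxial to each other; O4 and O5 are free. The fragile parts are: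
- the two cinnamate esters, which base cleaves and moves from O3 to O4 and O5;
- the free catechols, which oxidise easily to o-quinones and bind metals;
- the conjugated C=C bonds, which exclude hydrogenolysis and are light-sensitive;
- the O5/carboxyl pair, which can lactonise under dehydrating acid.

Because all four stereocentres can be bought, the real difficulty is regiochemical and tactical: O1 and O3 must be told apart from O4 and O5, a crowded tertiary hydroxyl next to a carboxyl carbon must be esterified, and every protecting group must come off without base. The key step exploits the Cβ–C1′ bond that joins each propenoate chain to its catechol ring. If both bonds are made last, the acyl group that must be forced onto O1 and O3 shrinks to a bare acryloyl group, and the catechol rings stay out of all chemistry on the cyclohexane ring.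

## Logic of the disconnections

**14 to 13.** No skeletal bond is cut; only protecting-group C–O bonds are cut on paper: the two ketal carbons on the catechol oxygens, the diacetal on O4/O5 and the benzylic O–CH2 bond of the ester. All three groups are chosen to fall to the same aqueous strong acid, so 13 should become 14 in one base-free operation. An all-silicon set (aryl silyl ethers, a disiloxane bridge on O4/O5, a 2-silylethyl ester) was weighed and set aside for two reasons. The silylethyl ester is not reliably cleaved by buffered hydrogen fluoride and needs basic fluoride, under which the O3 ester migrates and the catecholates oxidise. The disiloxane has no built-in preference for O4/O5 over O3/O4 or O3/O5. The demand on the forward step is that the cinnamate esters and the E double bonds outlast the acid.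

**13 to 8 and 10.** Both Cβ–C(aryl) bonds are cut. This removes the two oxidation-prone aryl rings from everything earlier and splits a 45-carbon intermediate into a small core and two copies of one simple aryl bromide. The forward step must arylate two acrylates at the terminal carbon only, with E geometry, once each, and must leave a benzylic ester, a tertiary α-acyloxy ester and three acetals alone. This calls for a catalyst that works near room temperature with a weak amine base.

**8 to 5 and 6.** The O1–C(=O) and O3–C(=O) bonds are cut. The acyl donor 6 is the smallest and most electrophilic enoyl chloride available, which is what the hindered, electron-poor tertiary O1–H needs. The forward step must drive the second, slower acylation to completion without polymerising the acrylate.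

**5 to 2 and 3 (through 4).** The ester O–CH2(aryl) bond is cut and the methyl ester restored. A methyl ester comes for free with the diacetal, but at the end it could only be removed with hydroxide, which the target does not survive. Exchanging it at this early, robust stage costs one operation and buys an ester that acid removes. The forward step must alkylate the carboxylate and not the two hydroxyls.

**2 to 1.** The four acetal C–O bonds on O4/O5 and the ester O–CH3 bond are cut, returning the unprotected chiral-pool acid. The gain is that all four ring stereocentres and the O4/O5 versus O1/O3 distinction come from one operation. The forward step must select the trans-diequatorial diol, which a six-membered bis-acetal does under thermodynamic control.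

**10 to 9.** The two ketal C–O bonds are cut. The forward step is a simple ketalisation of a catechol that already carries the halogen at the right position.

## Other disconnections considered

**Alternative 1: Ireland–Claisen ring contraction.**
- Cut: the ring bond C1–C2, which traces the carbocycle back to the six-membered vinyl lactone A1.
- Forward key step: A1 would be enolised and O-silylated, then rearranged [3,3] through the boat-like transition state that the lactone ring enforces. C2 is delivered to the face of C1 on which the vinyl group sits, so the C4 configuration of A1 (vinyl trans to O5) is transferred to C1. Hydrolysis of the silyl ester would give acid A2 with O1 trans to O5 and a C3=C4 alkene.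
- In its favour: a stereospecific pericyclic step builds the quaternary C1 without a metal and does not depend on the chiral pool. Either enantiomer, C1 or C5 variants and labelled rings would be reachable, and the alkene of A2 invites cis-dihydroxylation anti to O5 to set C3 and C4.
- Against it here: A1 must first be made enantiopure. After A2 the C3 and C4 oxygens must still be introduced, O3 told apart from O4, and the two identical silyl ethers on O1 and O5 differentiated. No ester or Cβ–aryl bond is addressed, so the caffeoyl groups would still need the chemistry of the chosen plan.
- Comparison: on structure, it constructs one ring, one C–C bond and one stereocentre that the chosen plan obtains in 1; the chosen plan forms only the two aryl–alkene bonds. On mechanism, the rearrangement is the equal or the better of the Heck step in predictability and in leaving no palladium to remove, and it is better for analogue flexibility. On step economy it is clearly worse, since reaching A2 alone is expected to take more operations than the whole chosen route.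

**Alternative 2: acyloxyacrolein Diels–Alder.**
- Cut: C2–C3 and C1–C6, tracing the ring to dienophile A3 and buta-1,3-diene A4.
- Forward key step: a chiral ammonium salt would condense with the aldehyde of A3 to an iminium ion. A4 would add to the activated C=CH2 bond in one concerted [4+2] event, with the catalyst shielding one face so that C1 is set. Hydrolysis would release A5.
- In its favour: one catalytic asymmetric step makes the ring and C1. The tertiary O1 ester is present from the start, built on an enol oxygen rather than by acylating a hindered tertiary alcohol; on this point it is better than the chosen plan, whose step 3 must force that acylation. The phosphonate is a latent caffeate: Horner–Wadsworth–Emmons olefination with aldehyde A6 would give the E-propenoate without a transition metal, the equal of the Heck step in E-selectivity.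
- Against it here: A5 carries only C1. The aldehyde must be oxidised to the acid, and the three oxygens at C3, C4 and C5 must be grown from one C4=C5 alkene, with C3 an unactivated methylene. The O3 ester still needs a separate acylation. A4 is a gaseous, sluggish diene, and the enantiopurity would rest on a catalyst, whereas 1 is enantiopure by origin.
- Comparison: on structure, it creates the ring and one stereocentre but leaves three stereocentres to be made, whereas the chosen plan makes none. On mechanism, an organocatalytic cycloaddition stands against an organopalladium cross-coupling, both well-understood classes. On step economy it is far longer.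

**Alternative 3: ring-closing metathesis on a γ-lactone template.**
- Cut: the C3=C4 bond, tracing the carbocycle to the diene lactone A7, which has allyl on C1 and vinyl on C5, cis to each other.
- Forward key step: the second-generation Grubbs catalyst would load onto one terminal alkene, and the ruthenium carbene would close onto the other by [2+2] and retro-[2+2] with loss of the two terminal methylene carbons. The lactone holds the two chains on one face, so the six-membered ring should close readily to the bridged lactone A8.
- In its favour: A8 has C1 and C5 set, and O5 and the carboxyl group are tied up in the lactone, leaving O1 as the only hydroxyl. Singling out O1 therefore needs no protecting group, which is the equal or the better of the chosen plan on that point. Dihydroxylation of C3=C4 from the face away from the lactone bridge would give the natural cis-3,4-diol, and in the lactone O3 is equatorial and O4 axial, which should help a selective O3 acylation.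
- Against it here: A7 needs its own enantioselective synthesis with two stereocentres. The lactone would have to be opened at the very end, without base, in the presence of two cinnamate esters, and that hydrolysis has doubtful selectivity. The ring it builds is already present in 1.
- Comparison: on structure, it forms one ring and one C=C bond that is then consumed, while the chosen plan forms two bonds that remain in the target. On mechanism, both are catalytic transition-metal steps of comparable reliability. On step economy it is worse by the whole synthesis of A7 plus dihydroxylation and lactone opening.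

Key step: step 5

Remark on numbering: the ring is numbered as in (−)-quinic acid. C1 carries the carboxyl group, O3 is cis to O4, and O5 is trans to O4 and cis to the carboxyl group. "Quinate" in the names means this (1S,3R,4S,5R) skeleton with unchanged configuration.

Remark on structures: the ring configuration of the key-step precursor 8 and product 13 was compared centre by centre with 14 and with 1 and agrees; no structural correction was needed. The acylated secondary oxygen is O3. The changes made concern protecting groups only.

Remark on intermediates: partly reacted species are numbered as non-isolated intermediates where defined compounds are passed through (steps 2, 3 and 5). In steps 1 and 6 several events overlap in no fixed order.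

## Steps

Step 1
Reactants: 1 (−)-quinic acid
Product: 2 methyl 4,5-O-[(2S,3S)-2,3-dimethoxybutane-2,3-diyl]quinate
Conditions: butane-2,3-dione, HC(OMe)3, camphorsulfonic acid (cat.), MeOH, reflux
Reagents that add atoms: butane-2,3-dione, CC(=O)C(C)=O; methanol, CO; trimethyl orthoformate, COC(OC)OC
Why: Fischer esterification and butane-2,3-diacetal formation run in the same pot under thermodynamic control; the six-membered bis-acetal sits comfortably only across the trans-diequatorial O4/O5 pair, so O1 and O3 stay free. The two new acetal stereocentres are set by the double anomeric effect (both methoxy groups axial, both methyl groups equatorial on the chair dioxane), which with this diol means S,S; the ring stereocentres of 1 are untouched.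

Step 2
Reactants: 2 methyl 4,5-O-[(2S,3S)-2,3-dimethoxybutane-2,3-diyl]quinate; 3 4-methoxybenzyl chloride
Product: 5 4-methoxybenzyl 4,5-O-[(2S,3S)-2,3-dimethoxybutane-2,3-diyl]quinate, via cesium carboxylate 4 (not isolated)
Conditions: CsOH·H2O (1.05 equiv), MeOH/H2O, rt; evaporate, toluene azeotrope; then 3, n-Bu4NI (cat.), DMF, rt
Reagents that add atoms: cesium hydroxide monohydrate, [Cs+].[OH-].O
Why: Saponification of the unhindered α-hydroxy methyl ester (acyl–oxygen cleavage) followed by SN2 O-alkylation of the cesium carboxylate, which is far more nucleophilic in DMF than the neutral secondary and tertiary hydroxyls. The diacetal is inert to base, and the exchange gives an ester that acid, not hydroxide, removes at the end.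

Step 3
Reactants: 5 4-methoxybenzyl 4,5-O-[(2S,3S)-2,3-dimethoxybutane-2,3-diyl]quinate; 6 acryloyl chloride
Product: 8 4-methoxybenzyl 1,3-di-O-acryloyl-4,5-O-[(2S,3S)-2,3-dimethoxybutane-2,3-diyl]quinate, via 3-O-monoacrylate 7 (not isolated)
Conditions: 6 (5 equiv), i-Pr2NEt, DMAP (0.3 equiv), BHT (trace), CH2Cl2, 0 °C → rt
Reagents that add atoms: none
Why: DMAP-catalysed acylation with the smallest enoyl donor; the axial secondary O3–H should react first (7), and the excess reagent should then esterify the tertiary O1–H, which is hindered by the 1,3-diaxial O3 ester and deactivated by the neighbouring ester carbonyl. The hindered amine and the radical inhibitor limit conjugate addition and polymerisation; no stereocentre is involved.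

Step 4
Reactants: 9 4-bromobenzene-1,2-diol
Product: 10 5-bromo-2,2-dimethyl-1,3-benzodioxole
Conditions: Me2C(OMe)2, p-TsOH·H2O (cat.), toluene, reflux, MeOH removed over 4 Å molecular sieves
Reagents that add atoms: 2,2-dimethoxypropane, COC(C)(C)OC
Why: Acid-catalysed transketalisation of the catechol, driven by removal of methanol. The cyclic ketal is stable to amines, palladium and heat, unlike aryl silyl ethers, and is released by aqueous strong acid together with the other groups.

Step 5
Reactants: 8 4-methoxybenzyl 1,3-di-O-acryloyl-4,5-O-[(2S,3S)-2,3-dimethoxybutane-2,3-diyl]quinate; 10 5-bromo-2,2-dimethyl-1,3-benzodioxole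
Product: 13 4-methoxybenzyl 1,3-bis-O-[(E)-3-(2,2-dimethyl-1,3-benzodioxol-5-yl)prop-2-enoyl]-4,5-O-[(2S,3S)-2,3-dimethoxybutane-2,3-diyl]quinate, via 3-O-arylpropenoyl 1-O-acrylate 11 (not isolated), via 1-O-arylpropenoyl 3-O-acrylate 12 (not isolated)
Conditions: 10 (2.6 equiv), Pd2(dba)3 (3 mol%), [(t-Bu)3PH]BF4 (12 mol%), Cy2NMe (3 equiv), 1,4-dioxane, rt → 50 °C, argon
Reagents that add atoms: none
Why: Twofold Mizoroki–Heck arylation; the closest known type is the coupling of aryl bromides, electron-rich ones included, with acrylate esters under tris(dibenzylideneacetone)dipalladium, tri-tert-butylphosphine and a hindered amine near room temperature. The bulky phosphine gives a monoligated zerovalent palladium species that inserts into the C–Br bond of 10; the arylpalladium bromide (divalent palladium) binds the acrylate, and syn carbopalladation puts the aryl group on the unsubstituted terminal carbon and palladium on the carbon next to the carbonyl. Rotation about the new single bond and syn β-hydride elimination, through the conformer with aryl and ester groups anti, release the E-propenoate, and the amine takes HBr from the palladium hydride to restart the cycle. The two acrylates are insulated from each other by the ring and their reacting CH2 termini lie four atoms from the crowded C1 and C3, so each should behave as a simple alkyl acrylate, passing through 11 and 12. No ring is closed and no stereocentre is formed; the four ring stereocentres and the two acetal centres take no part. The step needs β-regioselectivity, E geometry, a single arylation of each alkene and full conversion of both: the first two are inherent to insertion into an electron-poor monosubstituted alkene followed by syn elimination, the third follows because the β-aryl acrylate formed is a much poorer acceptor, and the fourth is served by the excess of 10. The low temperature and weak base spare the tertiary α-acyloxy ester, the benzylic ester, the diacetal and the aryl ketals.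

Step 6
Reactants: 13 4-methoxybenzyl 1,3-bis-O-[(E)-3-(2,2-dimethyl-1,3-benzodioxol-5-yl)prop-2-enoyl]-4,5-O-[(2S,3S)-2,3-dimethoxybutane-2,3-diyl]quinate
Product: 14 1,3-di-O-[(E)-caffeoyl]quinic acid (1,3-dicaffeoylquinic acid)
Conditions: TFA/H2O (9:1), anisole (20 equiv), 0 °C → rt, dark; evaporate below 30 °C
Reagents that add atoms: none
Why: One acidolysis removes everything: the 4-methoxybenzyl ester ionises by alkyl–oxygen cleavage and its cation is trapped by anisole, while the diacetal and the two aryl isopropylidene ketals hydrolyse through oxocarbenium ions, the water ending in the carbonyl by-products. Cinnamate esters tolerate acid at room temperature, and the absence of base avoids acyl migration to O4/O5 and catechol oxidation; no stereocentre is touched.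

## Compound list

1 | (−)-quinic acid, (1S,3R,4S,5R)-1,3,4,5-tetrahydroxycyclohexane-1-carboxylic acid | O[C@@H]1C[C@@](O)(C(=O)O)C[C@@H](O)[C@@H]1O | starting material
2 | methyl 4,5-O-[(2S,3S)-2,3-dimethoxybutane-2,3-diyl]quinate, i.e. methyl (2S,3S,4aR,6S,8R,8aR)-6,8-dihydroxy-2,3-dimethoxy-2,3-dimethyloctahydrobenzo[b][1,4]dioxine-6-carboxylate (trans-fused, both OMe axial) | O[C@@H]1C[C@@](O)(C(=O)OC)C[C@@H](O[C@](C)(OC)[C@@]2(C)OC)[C@@H]1O2 | intermediate
3 | 4-methoxybenzyl chloride | COc1ccc(CCl)cc1 | starting material
4 | cesium 4,5-O-[(2S,3S)-2,3-dimethoxybutane-2,3-diyl]quinate | O[C@@H]1C[C@@](O)(C(=O)[O-])C[C@@H](O[C@](C)(OC)[C@@]2(C)OC)[C@@H]1O2.[Cs+] | intermediate (not isolated)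
5 | 4-methoxybenzyl 4,5-O-[(2S,3S)-2,3-dimethoxybutane-2,3-diyl]quinate | O[C@@H]1C[C@@](O)(C(=O)OCc3ccc(OC)cc3)C[C@@H](O[C@](C)(OC)[C@@]2(C)OC)[C@@H]1O2 | intermediate
6 | acryloyl chloride | C=CC(=O)Cl | starting material
7 | 4-methoxybenzyl 3-O-acryloyl-4,5-O-[(2S,3S)-2,3-dimethoxybutane-2,3-diyl]quinate | C=CC(=O)O[C@@H]1C[C@@](O)(C(=O)OCc3ccc(OC)cc3)C[C@@H](O[C@](C)(OC)[C@@]2(C)OC)[C@@H]1O2 | intermediate (not isolated)
8 | 4-methoxybenzyl 1,3-di-O-acryloyl-4,5-O-[(2S,3S)-2,3-dimethoxybutane-2,3-diyl]quinate | C=CC(=O)O[C@@H]1C[C@@](OC(=O)C=C)(C(=O)OCc3ccc(OC)cc3)C[C@@H](O[C@](C)(OC)[C@@]2(C)OC)[C@@H]1O2 | intermediate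
9 | 4-bromobenzene-1,2-diol | Brc1ccc(O)c(O)c1 | starting material
10 | 5-bromo-2,2-dimethyl-1,3-benzodioxole | CC1(C)Oc2ccc(Br)cc2O1 | intermediate
11 | 4-methoxybenzyl 1-O-acryloyl-3-O-[(E)-3-(2,2-dimethyl-1,3-benzodioxol-5-yl)prop-2-enoyl]-4,5-O-[(2S,3S)-2,3-dimethoxybutane-2,3-diyl]quinate | O=C(/C=C/c1ccc2OC(C)(C)Oc2c1)O[C@@H]1C[C@@](OC(=O)C=C)(C(=O)OCc2ccc(OC)cc2)C[C@@H](O[C@](C)(OC)[C@@]2(C)OC)[C@@H]1O2 | intermediate (not isolated)
12 | 4-methoxybenzyl 3-O-acryloyl-1-O-[(E)-3-(2,2-dimethyl-1,3-benzodioxol-5-yl)prop-2-enoyl]-4,5-O-[(2S,3S)-2,3-dimethoxybutane-2,3-diyl]quinate | C=CC(=O)O[C@@H]1C[C@@](OC(=O)/C=C/c2ccc3OC(C)(C)Oc3c2)(C(=O)OCc2ccc(OC)cc2)C[C@@H](O[C@](C)(OC)[C@@]2(C)OC)[C@@H]1O2 | intermediate (not isolated)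
13 | 4-methoxybenzyl 1,3-bis-O-[(E)-3-(2,2-dimethyl-1,3-benzodioxol-5-yl)prop-2-enoyl]-4,5-O-[(2S,3S)-2,3-dimethoxybutane-2,3-diyl]quinate | O=C(/C=C/c1ccc2OC(C)(C)Oc2c1)O[C@@H]1C[C@@](OC(=O)/C=C/c2ccc3OC(C)(C)Oc3c2)(C(=O)OCc2ccc(OC)cc2)C[C@@H](O[C@](C)(OC)[C@@]2(C)OC)[C@@H]1O2 | intermediate
14 | 1,3-di-O-[(E)-caffeoyl]quinic acid | O=C(/C=C/c1ccc(O)c(O)c1)O[C@@H]1C[C@@](OC(=O)/C=C/c2ccc(O)c(O)c2)(C(=O)O)C[C@@H](O)[C@@H]1O | target

## Step count and least certain steps

Total step count: 6. Longest linear sequence: 5 steps (steps 1, 2, 3, 5 and 6, from 1 to 14); step 4 is a one-step branch.

**Step 5 (key step).** The most likely failure is stalling after the first arylation: slow oxidative addition to the electron-rich bromide lets the catalyst aggregate to palladium black, the second acrylate is left untouched (11 and 12 persist), and 10 is lost by reductive debromination. The fallback makes the C–C bond on a substrate that can be forced and attaches the finished acyl group by classical acylation. It sets out from 10 and 5. A Mizoroki–Heck coupling of 10 with acrylic acid (Pd(OAc)2, P(o-tol)3, Et3N, MeCN, 90 °C) should give (E)-3-(2,2-dimethyl-1,3-benzodioxol-5-yl)prop-2-enoic acid F1. Oxalyl chloride with a trace of DMF in CH2Cl2 should convert it into (E)-3-(2,2-dimethyl-1,3-benzodioxol-5-yl)prop-2-enoyl chloride F2. An excess of F2 with DMAP and pyridine in CH2Cl2 at rt to 40 °C should esterify O3 and then O1 of 5, so the route is rejoined at 13.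

**Step 3.** The most likely failure is incomplete esterification of the tertiary O1–H: the reaction stalls at 7 because the acid chloride is consumed by amine-initiated oligomerisation and conjugate addition faster than the hindered hydroxyl attacks it. The fallback uses a masked acrylate that tolerates forcing conditions. It sets out from 5. Treatment with 3-chloropropanoyl chloride, pyridine and catalytic DMAP in CH2Cl2 at 0 to 40 °C should give 4-methoxybenzyl 1,3-bis-O-(3-chloropropanoyl)-4,5-O-[(2S,3S)-2,3-dimethoxybutane-2,3-diyl]quinate F3. Et3N in CH2Cl2 at rt should then remove two equivalents of HCl by E1cB elimination, and the route is rejoined at 8.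

**Step 6.** The most likely failure is slow hydrolysis of the aryl ketals, which prolongs the acid exposure. During that time three things can happen: lactonisation between O5 and the carboxyl group, acid-catalysed acyl migration, or C-benzylation of the freed catechol rings by the 4-methoxybenzyl cation. The fallback splits the endgame so that the catechols are freed by fluoride and the acid stage lasts only as long as the ester and diacetal need. It sets out from 9 and 8. TBSCl and imidazole in DMF should give 4-bromo-1,2-bis(tert-butyldimethylsilyloxy)benzene F4. Coupling of F4 with 8 under the conditions of step 5 should give 4-methoxybenzyl 1,3-bis-O-[(E)-3,4-bis(tert-butyldimethylsilyloxy)cinnamoyl]-4,5-O-[(2S,3S)-2,3-dimethoxybutane-2,3-diyl]quinate F5. Et3N·3HF in THF at 0 °C to rt, a weakly acidic fluoride source that cannot move esters while O4 and O5 are still blocked, should give 4-methoxybenzyl 1,3-di-O-[(E)-caffeoyl]-4,5-O-[(2S,3S)-2,3-dimethoxybutane-2,3-diyl]quinate F6. A short treatment with TFA/H2O (9:1) and anisole at 0 °C should then release the target, and the route is rejoined at 14.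

**Step 2.** The most likely failure is loss of the alkylating agent to residual hydroxide and water in the crude salt, with some 2 carried through unsaponified and some alkylation at hydroxyl oxygen. The fallback separates the two events and esterifies under neutral conditions. It sets out from 2. LiOH in THF/H2O, then careful acidification with dilute HCl at 0 °C and extraction, should give 4,5-O-[(2S,3S)-2,3-dimethoxybutane-2,3-diyl]quinic acid F7. O-(4-Methoxybenzyl)-N,N′-diisopropylisourea in THF at rt alkylates only the carboxylic acid, and the route is rejoined at 5.

## Further compounds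

F1 | step 5 | (E)-3-(2,2-dimethyl-1,3-benzodioxol-5-yl)prop-2-enoic acid | CC1(C)Oc2ccc(/C=C/C(=O)O)cc2O1
F2 | step 5 | (E)-3-(2,2-dimethyl-1,3-benzodioxol-5-yl)prop-2-enoyl chloride | CC1(C)Oc2ccc(/C=C/C(=O)Cl)cc2O1
F3 | step 3 | 4-methoxybenzyl 1,3-bis-O-(3-chloropropanoyl)-4,5-O-[(2S,3S)-2,3-dimethoxybutane-2,3-diyl]quinate | ClCCC(=O)O[C@@H]1C[C@@](OC(=O)CCCl)(C(=O)OCc3ccc(OC)cc3)C[C@@H](O[C@](C)(OC)[C@@]2(C)OC)[C@@H]1O2
F4 | step 6 | 4-bromo-1,2-bis(tert-butyldimethylsilyloxy)benzene | Brc1ccc(O[Si](C)(C)C(C)(C)C)c(O[Si](C)(C)C(C)(C)C)c1
F5 | step 6 | 4-methoxybenzyl 1,3-bis-O-[(E)-3,4-bis(tert-butyldimethylsilyloxy)cinnamoyl]-4,5-O-[(2S,3S)-2,3-dimethoxybutane-2,3-diyl]quinate | O=C(/C=C/c1ccc(O[Si](C)(C)C(C)(C)C)c(O[Si](C)(C)C(C)(C)C)c1)O[C@@H]1C[C@@](OC(=O)/C=C/c2ccc(O[Si](C)(C)C(C)(C)C)c(O[Si](C)(C)C(C)(C)C)c2)(C(=O)OCc2ccc(OC)cc2)C[C@@H](O[C@](C)(OC)[C@@]2(C)OC)[C@@H]1O2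
F6 | step 6 | 4-methoxybenzyl 1,3-di-O-[(E)-caffeoyl]-4,5-O-[(2S,3S)-2,3-dimethoxybutane-2,3-diyl]quinate | O=C(/C=C/c1ccc(O)c(O)c1)O[C@@H]1C[C@@](OC(=O)/C=C/c2ccc(O)c(O)c2)(C(=O)OCc2ccc(OC)cc2)C[C@@H](O[C@](C)(OC)[C@@]2(C)OC)[C@@H]1O2
F7 | step 2 | 4,5-O-[(2S,3S)-2,3-dimethoxybutane-2,3-diyl]quinic acid | O[C@@H]1C[C@@](O)(C(=O)O)C[C@@H](O[C@](C)(OC)[C@@]2(C)OC)[C@@H]1O2
A1 | alternative 1 | 3,5-bis(tert-butyldimethylsilyloxy)-6-vinyltetrahydro-2H-pyran-2-one, 5-silyloxy trans to 6-vinyl (3,5-cis epimer drawn; C3 is erased on enolisation) | C=C[C@@H]1OC(=O)[C@@H](O[Si](C)(C)C(C)(C)C)C[C@H]1O[Si](C)(C)C(C)(C)C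
A2 | alternative 1 | 1,5-bis(tert-butyldimethylsilyloxy)cyclohex-3-ene-1-carboxylic acid, O1 trans to O5 (quinic numbering) | C1=C[C@H](O[Si](C)(C)C(C)(C)C)C[C@](O[Si](C)(C)C(C)(C)C)(C(=O)O)C1
A3 | alternative 2 | 3-oxoprop-1-en-2-yl 2-(diethoxyphosphoryl)acetate | C=C(C=O)OC(=O)CP(=O)(OCC)OCC
A4 | alternative 2 | buta-1,3-diene | C=CC=C
A5 | alternative 2 | (S)-1-formylcyclohex-3-en-1-yl 2-(diethoxyphosphoryl)acetate | C1C[C@@](OC(=O)CP(=O)(OCC)OCC)(C=O)CC=C1
A6 | alternative 2 | 2,2-dimethyl-1,3-benzodioxole-5-carbaldehyde | CC1(C)Oc2ccc(C=O)cc2O1
A7 | alternative 3 | 3-allyl-3-hydroxy-5-vinyldihydrofuran-2(3H)-one, allyl and vinyl cis, natural quinide series | C=CC[C@@](O)(C(=O)O1)C[C@@H]1C=C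
A8 | alternative 3 | 1-hydroxy-6-oxabicyclo[3.2.1]oct-3-en-7-one, natural quinide series | C=2C[C@@](O)(C(=O)O1)C[C@@H]1C=2
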